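**One number.** I decided to follow one number through the alder run: the pool W, the part of the charge that is neither starting material, target nor homo product.

| flask | starting material | partner | remark | time |
|---|---|---|---|---|
| alder | 0.10 M | 0.15 M | run made earlier |  |
| larch | 0.10 M | 0.075 M | run made earlier |  |
| ash | 0.10 M | 0.30 M | run made earlier |  |
| elm | 0.050 M | 0.15 M | run made earlier |  |
| east | 0.10 M | 0.150 M | everything together at the start | 15 h |
| south | 0.10 M (fed, over 10 h) | 0.150 M | all else is in the flask from the start; the feed brings no volume worth counting | 15 h |
| west | 0.10 M | 0.150 M (fed, over 10 h) | all else is in the flask from the start; the feed brings no volume worth counting | 15 h |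

| run | time / h | homo product / % | target / % | starting material / % |
|---|---|---|---|---|
| alder | 1.33 | 3 | 3 | 31 |
| alder | 3.00 | 4 | 13 | 26 |
| alder | 6.00 | 9 | 18 | 18 |
| alder | 15.0 | 41 | 15 | 1 |
| larch | 1.00 | 0 | 0 | 39 |
| larch | 2.00 | 2 | 3 | 29 |
| larch | 5.00 | 10 | 12 | 22 |
| larch | 12.0 | 37 | 11 | 11 |
| ash | 1.50 | 0 | 11 | 35 |
| ash | 4.00 | 3 | 26 | 21 |
| ash | 8.00 | 8 | 27 | 16 |
| ash | 12.0 | 24 | 29 | 8 |
| elm | 1.00 | 0 | 6 | 37 |
| elm | 2.00 | 3 | 12 | 29 |
| elm | 5.00 | 0 | 18 | 22 |
| elm | 12.0 | 15 | 19 | 8 |

(scatter of a reading: 2 percentage points)

- a species is counted by the starting material in it: one homo product counts as two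
- the numbers in the tables scatter by 2 percentage points (one standard deviation)
- a reading or a percentage of target counts all its forms, free or not

- which flask leads in amount of homo product, in percent of the starting material charged ("all alike" within 1.5 percentage points) (east / south / west / all alike)
- how much homo product is there at the end, in percent of the starting material charged: east
- how much homo product is there at the end, in percent of the starting material charged: south
- how much homo product is there at the end, in percent of the starting material charged: west

**First instants.** In alder at 1.33 h, starting material read 31 %, while target and homo product read 3 % and 3 %. So W read 63.0 %: charge had entered the pool ahead of the products.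

**The middle.** Alder's target read 18 % at 6.00 h and 15 % at 15.0 h, so it had stopped gaining, within the scatter. Over that stretch homo product climbed from 9 % to 41 %, while W went from 55.0 % to 43.0 %.

**The end.** Homo product's slope there, over the square of the mean W (49.0 %), read 0.148 /h. This pool clock κ, the fraction of charge turned into homo product per hour per squared pool fraction, is an apparent second-order coefficient. Elm, at 0.050 M, had a mean W of 59.0 % and read 0.0616 /h, so I let κ scale with the charge.

**My reckoning.** East repeats alder's recipe, so I expected 41 %. For south I added alder's final target to its mean W, as the pool of the last 5.00 h, and κ gave 30.3 % from that stretch. For west I made no number.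

**The forecast.** It gave 40 % for east, 18 % for south and 45 % for west, with west leading, and its whole south is lower than my figure for the last stretch of south: “South keeps the pool dilute and late, so much less.”

**The flasks.** Of the flasks, east led with 40.2 %, against 33.5 % in south and 35.2 % in west. South ended with 3.27 % of target, against 17.5 % in east. South's W went from 61.7 % at 10.0 h to 51.7 % at 15.0 h; κ on that mean gives 24 percentage points, and the flask gained 23 points.

    second intermediate → side product (k = 2.73 × 10⁻⁴ /s)
    2 open intermediate → homo product (k = 5.10 × 10⁻⁴ /M/s)
    starting material ⇌ dormant form (K = 1.28, k = 2.82 × 10⁻⁴ /s)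
    partner + target ⇌ idle adduct, settled at all times (K = 30.0 /M)
    starting material → open intermediate (k = 8.38 × 10⁻⁵ /s)
    partner → second intermediate (k = 3.55 × 10⁻⁴ /s)
    open intermediate + second intermediate → target (k = 0.00231 /M/s)

**Less charge.** The second flask is east with 0.040 M of starting material. There κ scales to 0.0592 /h, and with elm's mean W in place of alder's, east's homo product scales to 23.3 %. The flask gives 25.2 %.

The runs stem from a simulated flask for an exercise, and the scatter is random.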